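Labels: C1 angelate carbinol, C2=C3 alkene (Me on C3), C4 CH2, C5 veratrate carbinol, C6 fusion CH, C7 fusion C(Me), C8/C9 CH2, C10 C(OH)i-Pr; ring A = C1–C7 (seven-membered), ring B = C6–C10 (five-membered).
Feature used: ring A is a hidden cyclohepta-1,4-diene. C2=C3 and a C5=C6 enol ether (C5 at ketone level) sit on both sides of C4H2, and the C1–C7 bond between the carbinol and the quaternary fusion carbon lies opposite, so a retro-Cope step leads to a cis-dialkenylcyclopropane C3–C4–C5.
Late disconnections: C1 angelate and C5 veratrate (acylations), C10–i-Pr (organocerium on the ring-B ketone), C6–H and C5–H (protonation and reduction of the enol ether), C1–O (from C1–B with retention).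
Early disconnections: E-alkenylboronate (Takai–Utimoto) from a cyclopropanecarbaldehyde; C3–Me by enolate methylation; C3 as a carbene (ethyl diazoacetate, copper–bis(oxazoline)) onto the C4=C5 silyl enol ether of a 2-acetyl-3-methylcyclopentenone ketal.
Ring order: ring B is bought (3-methylcyclopent-2-en-1-one), the cyclopropane is built on it, and ring A is closed last by the rearrangement.

Key step: step 10

Remark: labels C1–C10 serve as locants throughout, β is the face of C6–H and α the face of the C7 methyl; the sense of induction in step 5 is assigned by analogy with simple 1,1-disubstituted alkenes, and the antipodal ligand is equally available.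

Step 1
Reactants: 1 3-methylcyclopent-2-en-1-one
Product: 3 2-bromo-3-methylcyclopent-2-en-1-one, via dibromo ketone 2 (not isolated)
Conditions: Br2, CH2Cl2, 0 °C; then Et3N, 0 °C → rt
Reagents that add atoms: bromine, BrBr
Why: Bromination–dehydrobromination, in which bromine adds to the enone alkene and triethylamine removes the acidic C6 hydrogen with loss of the tertiary C7 bromide, is the standard way to a 2-bromocycloalkenone and leaves no stereocentre.

Step 2
Reactants: 3 2-bromo-3-methylcyclopent-2-en-1-one
Product: 4 6-bromo-7-methyl-1,4-dioxaspiro[4.4]non-6-ene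
Conditions: HOCH2CH2OH, p-TsOH (cat.), benzene, Dean–Stark, reflux
Reagents that add atoms: ethylene glycol, OCCO
Why: Acid-catalysed ketalisation with azeotropic removal of water, in which the vinylic bromine holds the alkene at C6=C7 so that no deconjugated isomer forms.

Step 3
Reactants: 4 6-bromo-7-methyl-1,4-dioxaspiro[4.4]non-6-ene
Product: 6 1-(7-methyl-1,4-dioxaspiro[4.4]non-6-en-6-yl)ethan-1-one, via vinyllithium 5 (not isolated)
Conditions: n-BuLi, THF, −78 °C; then MeC(O)N(OMe)Me, −78 → 0 °C; then H2O
Reagents that add atoms: N-methoxy-N-methylacetamide, CC(=O)N(C)OC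
Why: Bromine–lithium exchange is faster than any attack on the ketal and gives an α-keto vinyl anion equivalent, whose Weinreb acylation stops at the ketone because the chelated tetrahedral adduct survives until the quench.

Step 4
Reactants: 6 1-(7-methyl-1,4-dioxaspiro[4.4]non-6-en-6-yl)ethan-1-one
Product: 8 tert-butyldimethyl{[1-(7-methyl-1,4-dioxaspiro[4.4]non-6-en-6-yl)ethenyl]oxy}silane, via lithium enolate 7 (not isolated)
Conditions: LDA, THF, −78 °C; then TBSCl, DMPU, −78 °C → rt
Reagents that add atoms: tert-butyldimethylsilyl chloride, CC(C)(C)[Si](C)(C)Cl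
Why: Kinetic enolisation with LDA removes a proton of the acetyl methyl group (cross-conjugated enolate, not the γ positions), and O-silylation gives the 2-silyloxydiene under base-only conditions that spare the ketal.

Step 5
Reactants: 8 2-silyloxydiene; 9 ethyl diazoacetate
Product: 10 ethyl (1R,2S)-2-(tert-butyldimethylsilyloxy)-2-(7-methyl-1,4-dioxaspiro[4.4]non-6-en-6-yl)cyclopropane-1-carboxylate (3R,5S in route labels; ester trans to the cyclopentenyl group and cis to OTBS)
Conditions: (CuOTf)2·C6H6 (1 mol %), (S,S)-t-Bu-box [2,2′-(propane-2,2-diyl)bis((4S)-4-tert-butyl-4,5-dihydrooxazole)] (2.2 mol %), CH2Cl2, rt, slow addition of 9; chromatography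
Reagents that add atoms: ethyl diazoacetate 9, CCOC(=O)C=[N+]=[N-]
Why: In this copper–bis(oxazoline) asymmetric cyclopropanation the electrophilic carbenoid takes only the electron-rich terminal C4=C5 enol ether (the tetrasubstituted C6=C7 alkene is inert), the ligand fixes the carbene face and so C3 as R, the ester should settle trans to the much larger cyclopentenyl group so that C5 follows as S, and the minor cis ester, which carries the opposite C5 configuration, is removed by chromatography.

Step 6
Reactants: 10 trans cyclopropane ester
Product: 12 ethyl (1S,2R)-2-(tert-butyldimethylsilyloxy)-1-methyl-2-(7-methyl-1,4-dioxaspiro[4.4]non-6-en-6-yl)cyclopropane-1-carboxylate (3S,5R in route labels; methyl cis to OTBS; ester cis to the cyclopentenyl group), via ester enolate 11 (not isolated)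
Conditions: LDA, THF, −78 °C; then MeI, −78 → −20 °C
Reagents that add atoms: iodomethane, CI
Why: Deprotonation–alkylation of a 2-silyloxycyclopropanecarboxylate is known to keep the ring intact at −78 °C; C3 becomes planar and methyl iodide should enter on the side of the slim C5–O bond, away from the doubly flanked cyclopentenyl group, which puts the ester cis to that group, a relation that a 2-diazopropanoate carbenoid (ester trans to the larger alkene substituent) would not be expected to favour.

Step 7
Reactants: 12 methylated cyclopropane ester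
Product: 13 [(1R,2S)-2-(tert-butyldimethylsilyloxy)-1-methyl-2-(7-methyl-1,4-dioxaspiro[4.4]non-6-en-6-yl)cyclopropyl]methanol (3R,5S in route labels)
Conditions: LiAlH4, Et2O, 0 °C → rt; then H2O
Reagents that add atoms: none
Why: Hydride reduction of the ester leaves silyl ether, ketal and alkene untouched, and the trans relation of CH2O and OTBS on the ring rules out silyl migration.

Step 8
Reactants: 13 cyclopropylmethanol
Product: 14 (1S,2S)-2-(tert-butyldimethylsilyloxy)-1-methyl-2-(7-methyl-1,4-dioxaspiro[4.4]non-6-en-6-yl)cyclopropane-1-carbaldehyde (3S,5S in route labels)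
Conditions: n-Pr4N[RuO4] (5 mol %), NMO, 4 Å MS, CH2Cl2, 0 °C → rt; used at once
Reagents that add atoms: none
Why: The Ley–Griffith oxidation is neutral and stops at the non-enolisable aldehyde, so the donor–acceptor cyclopropane is not opened, and the inner C7 methyl that later slows the Cope step should equally hold back the retro-Claisen shift of this cis-alkenyl cyclopropanecarbaldehyde at room temperature.

Step 9
Reactants: 14 cyclopropanecarbaldehyde; 15 2-(dichloromethyl)-4,4,5,5-tetramethyl-1,3,2-dioxaborolane
Product: 16 tert-butyldimethyl{[(1S,2R)-2-methyl-1-(7-methyl-1,4-dioxaspiro[4.4]non-6-en-6-yl)-2-[(E)-2-(4,4,5,5-tetramethyl-1,3,2-dioxaborolan-2-yl)ethenyl]cyclopropyl]oxy}silane (3R,5S in route labels; the two alkenyl groups cis)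
Conditions: 15, CrCl2, LiI, THF, rt
Reagents that add atoms: 2-(dichloromethyl)-4,4,5,5-tetramethyl-1,3,2-dioxaborolane 15, ClC(Cl)B1OC(C)(C)C(C)(C)O1
Why: In the Takai–Utimoto olefination the geminal dichromium reagent from 15 adds only to the aldehyde and elimination from the crowded adduct gives the E alkenylboronate, under near-neutral conditions that silyl ether and ketal tolerate.

Step 10
Reactants: 16 cis-dialkenylcyclopropane
Product: 17 (1R,7R)-allylboronate: ring A cyclohepta-2,5-diene fused to ring B; Bpin on C1 (β) trans to the C7 methyl (α); methyl on C3; OTBS on C5 of the C5=C6 enol ether; ethylene ketal at C10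
Conditions: toluene, BHT (cat.), base-washed sealed tube, 110 → 130 °C
Reagents that add atoms: none
Why: On heating, 16 folds both alkenes over the three-membered ring (endo boat) and a concerted suprafacial [3,3] shift breaks C3–C5 while C1–C7 forms, the release of cyclopropane strain making it irreversible. The closest known reaction type is the divinylcyclopropane–cycloheptadiene (Cope) rearrangement of 1-silyloxy-1,2-dialkenylcyclopropanes and of cis-2-vinylcyclopropyl cycloalkenes. Ring A is closed onto ring B by a pericyclic three-to-seven ring expansion, and the boat forces both new ring alkenes (C2=C3 and the C5=C6 enol ether) to be cis. C1 is controlled by the E geometry of the alkenylboronate (boron on the outer side of the boat) and C7 by the ring-B alkene (C8 outside, methyl inside), so boron ends cis to C8 and trans to the angular methyl, and the absolute sense is handed on from the (3R,5S) cyclopropane because the termini can meet only on the ring face that both alkenyl groups occupy. The concerted path must outrun C3–C5 homolysis (cis–trans isomerisation, loss of enantiopurity) and hydrogen or boron shifts: the cis arrangement is already in place, the C3 methyl is trans to the cyclopentenyl group so no homodienyl 1,5-hydrogen shift is open, and a 1,3-borotropic shift of the weakly Lewis acidic pinacol ester would lead uphill to a tertiary boronate. The inner methyl raises the barrier well above that of the parent system, hence the heating, with BHT and base-washed glass to protect the acid-labile enol ether–ketal array.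

Step 11
Reactants: 17 allylboronate
Product: 18 (1R,7S)-allylic alcohol: as 17 but with β-OH on C1
Conditions: NaBO3·4H2O, THF/H2O, rt
Reagents that add atoms: sodium perborate, O[B-]1(O)OO[B-](O)(O)OO1.[Na+].[Na+]
Why: Perborate oxidation moves C1 from boron to oxygen by a 1,2-shift with retention and without allylic transposition, and the mild nucleophilic oxidant leaves the hindered silyl enol ether, the ketal and the alkene alone.

Step 12
Reactants: 18 allylic alcohol
Product: 20 (1R,7S)-PMB ether: as 18 but with β-OCH2C6H4-4-OMe on C1, via sodium alkoxide 19 (not isolated)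
Conditions: NaH, THF/DMF, 0 °C; then PMBCl, n-Bu4NI (cat.), 0 °C → rt
Reagents that add atoms: 4-methoxybenzyl chloride, COc1ccc(CCl)cc1
Why: Williamson etherification under base-only conditions masks the neopentylic allylic C1 alcohol with a group that survives fluoride, SmI2, dilute acid and organocerium reagents and can later be removed oxidatively beside an ester.

Step 13
Reactants: 20 PMB ether silyl enol ether
Product: 21 (1R,6S,7S)-ketone: trans-fused; C5 ketone; C6–H β; C1 OPMB β; C2=C3 alkene; C10 ethylene ketal
Conditions: n-Bu4NF, AcOH (1:1.2), THF, −20 → 0 °C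
Reagents that add atoms: none
Why: Buffered fluoride cleaves only the enol O–Si bond and the enolate is protonated before it can expel a ketal oxygen; because ring B locks ring A in the boat in which the C7 methyl stands perpendicular to the enol plane, the proton should arrive on the opposite convex β face, which sets C6 (S) and the trans fusion.

Step 14
Reactants: 21 ketone
Product: 22 (1R,5S,6S,7S)-alcohol: as 21 but with β (equatorial) OH on C5 and C5–H anti to C6–H
Conditions: SmI2, H2O, THF, 0 °C
Reagents that add atoms: none
Why: Single-electron (ketyl) reduction, like dissolving-metal reduction of hindered cyclic ketones, should give the more stable equatorial alcohol (5S), whereas hydride reagents would be pushed by the axial C7 methyl to the β face and give the epimer.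

Step 15
Reactants: 22 hydroxy ketal
Product: 23 (1R,5S,6S,7S)-β-hydroxy ketone: as 22 but with the C10 ketone free
Conditions: 1 M aq. HCl, THF, 0 °C → rt
Reagents that add atoms: water, O
Why: Acid hydrolysis of the dioxolane frees the ring-B ketone, PMB ether and alkene being stable, and short exposure to dilute acid limits dehydration of the β-hydroxy ketone and enolisation at C6.

Step 16
Reactants: 23 β-hydroxy ketone
Product: 24 (1R,5S,6S,7S,10R)-diol: C10 with α-OH and β-isopropyl; C5 β-OH; C1 OPMB
Conditions: i-PrMgCl, CeCl3 (dried), THF, −78 → 0 °C (excess reagent); then H2O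
Reagents that add atoms: isopropylmagnesium chloride, CC(C)[Mg]Cl
Why: The weakly basic organocerium reagent adds to the hindered enolisable ketone instead of deprotonating or reducing it (one equivalent is spent on the C5–OH) and should attack the β face of ring B, on the side of C6–H and away from the C6–C5 bond and the C7 methyl, which sets C10 (R).

Step 17
Reactants: 24 diol; 25 3,4-dimethoxybenzoyl chloride
Product: 26 (1R,5S,6S,7S,10R)-C5 veratrate of 24
Conditions: 25, DMAP (cat.), Et3N, CH2Cl2, rt → 40 °C
Reagents that add atoms: 3,4-dimethoxybenzoyl chloride 25, COc1ccc(C(=O)Cl)cc1OC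
Why: DMAP-catalysed acylation takes the secondary C5 alcohol while the tertiary C10 alcohol does not react, as is usual for secondary/tertiary diols of this skeleton.

Step 18
Reactants: 26 PMB-protected veratrate
Product: 27 (1R,5S,6S,7S,10R)-C1 alcohol: as 26 but with free β-OH on C1
Conditions: DDQ, CH2Cl2/pH 7 buffer, 0 °C
Reagents that add atoms: none
Why: Oxidative PMB cleavage (hydride abstraction from the electron-rich benzylic position, then hydrolysis) spares the veratrate ring, which is deactivated by its carbonyl group, as well as the alkene and the tertiary alcohol.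

Step 19
Reactants: 27 C1 alcohol; 28 angelic acid
Product: 30 CNP0142353.1 (1R,5S,6S,7S,10R in route labels), via mixed anhydride 29 (not isolated)
Conditions: 28, 2,4,6-trichlorobenzoyl chloride, Et3N, toluene, rt; then 27, 80 °C (no DMAP)
Reagents that add atoms: angelic acid 28, C/C=C(/C)C(=O)O
Why: Yamaguchi-type esterification through the mixed anhydride without a nucleophilic catalyst is the known way to acylate hindered secondary alcohols with angelic acid without Z-to-E isomerisation to the tiglate, and the tertiary C10 alcohol stays free.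

Compound list
1 | 3-methylcyclopent-2-en-1-one | CC1=CC(=O)CC1 | starting material
2 | 2,3-dibromo-3-methylcyclopentan-1-one | CC1(Br)CCC(=O)C1Br | intermediate
3 | 2-bromo-3-methylcyclopent-2-en-1-one | CC1=C(Br)C(=O)CC1 | intermediate
4 | 6-bromo-7-methyl-1,4-dioxaspiro[4.4]non-6-ene | CC1=C(Br)C2(CC1)OCCO2 | intermediate
5 | (7-methyl-1,4-dioxaspiro[4.4]non-6-en-6-yl)lithium | [Li]C1=C(C)CCC12OCCO2 | intermediate
6 | 1-(7-methyl-1,4-dioxaspiro[4.4]non-6-en-6-yl)ethan-1-one | CC(=O)C1=C(C)CCC12OCCO2 | intermediate
7 | lithium 1-(7-methyl-1,4-dioxaspiro[4.4]non-6-en-6-yl)ethen-1-olate | [Li]OC(=C)C1=C(C)CCC12OCCO2 | intermediate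
8 | 2-silyloxydiene (TBS enol ether of 6) | C=C(O[Si](C)(C)C(C)(C)C)C1=C(C)CCC12OCCO2 | intermediate
9 | ethyl diazoacetate | CCOC(=O)C=[N+]=[N-] | starting material
10 | trans cyclopropane ester (3R,5S) | CCOC(=O)[C@@H]1C[C@@]1(O[Si](C)(C)C(C)(C)C)C2=C(C)CCC23OCCO3 | intermediate
11 | lithium ester enolate of 10 | [Li]OC(OCC)=C1C[C@@]1(O[Si](C)(C)C(C)(C)C)C2=C(C)CCC23OCCO3 | intermediate
12 | methylated cyclopropane ester (3S,5R) | C[C@]1(C(=O)OCC)C[C@@]1(O[Si](C)(C)C(C)(C)C)C2=C(C)CCC23OCCO3 | intermediate
13 | cyclopropylmethanol (3R,5S) | C[C@]1(CO)C[C@@]1(O[Si](C)(C)C(C)(C)C)C2=C(C)CCC23OCCO3 | intermediate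
14 | cyclopropanecarbaldehyde (3S,5S) | C[C@]1(C=O)C[C@@]1(O[Si](C)(C)C(C)(C)C)C2=C(C)CCC23OCCO3 | intermediate
15 | 2-(dichloromethyl)-4,4,5,5-tetramethyl-1,3,2-dioxaborolane | ClC(Cl)B1OC(C)(C)C(C)(C)O1 | starting material
16 | cis-dialkenylcyclopropane with E-alkenylboronate (3R,5S) | C[C@]1(/C=C/B2OC(C)(C)C(C)(C)O2)C[C@@]1(O[Si](C)(C)C(C)(C)C)C3=C(C)CCC34OCCO4 | intermediate
17 | bicyclic allylboronate (1R,7R) | CC1(C)OB(OC1(C)C)[C@@H]2C=C(C)CC(O[Si](C)(C)C(C)(C)C)=C3[C@]2(C)CCC34OCCO4 | intermediate
18 | C1 allylic alcohol (1R,7S) | O[C@@H]1C=C(C)CC(O[Si](C)(C)C(C)(C)C)=C2[C@]1(C)CCC23OCCO3 | intermediate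
19 | sodium alkoxide of 18 | [Na+].[O-][C@@H]1C=C(C)CC(O[Si](C)(C)C(C)(C)C)=C2[C@]1(C)CCC23OCCO3 | intermediate
20 | C1 PMB ether (1R,7S) | COc1ccc(CO[C@@H]2C=C(C)CC(O[Si](C)(C)C(C)(C)C)=C3[C@]2(C)CCC34OCCO4)cc1 | intermediate
21 | trans-fused C5 ketone (1R,6S,7S) | COc1ccc(CO[C@@H]2C=C(C)CC(=O)[C@@H]3[C@]2(C)CCC34OCCO4)cc1 | intermediate
22 | C5 β-alcohol (1R,5S,6S,7S) | COc1ccc(CO[C@@H]2C=C(C)C[C@H](O)[C@@H]3[C@]2(C)CCC34OCCO4)cc1 | intermediate
23 | β-hydroxy ketone (1R,5S,6S,7S) | COc1ccc(CO[C@@H]2C=C(C)C[C@H](O)[C@@H]3[C@]2(C)CCC3=O)cc1 | intermediate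
24 | C5,C10 diol (1R,5S,6S,7S,10R) | COc1ccc(CO[C@@H]2C=C(C)C[C@H](O)[C@@H]3[C@]2(C)CC[C@@]3(O)C(C)C)cc1 | intermediate
25 | 3,4-dimethoxybenzoyl chloride | COc1ccc(C(=O)Cl)cc1OC | starting material
26 | C5 veratrate, C1 PMB ether | COc1ccc(CO[C@@H]2C=C(C)C[C@H](OC(=O)c3ccc(OC)c(OC)c3)[C@@H]4[C@]2(C)CC[C@@]4(O)C(C)C)cc1 | intermediate
27 | C5 veratrate, C1 alcohol | O[C@@H]1C=C(C)C[C@H](OC(=O)c2ccc(OC)c(OC)c2)[C@@H]3[C@]1(C)CC[C@@]3(O)C(C)C | intermediate
28 | angelic acid | C/C=C(/C)C(=O)O | starting material
29 | angelic 2,4,6-trichlorobenzoic anhydride | C/C=C(/C)C(=O)OC(=O)c1c(Cl)cc(Cl)cc1Cl | intermediate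
30 | CNP0142353.1 | C/C=C(/C)C(=O)O[C@@H]1C=C(C)C[C@H](OC(=O)c2ccc(OC)c(OC)c2)[C@@H]2[C@]1(C)CC[C@@]2(O)C(C)C | target

Total step count: 19. Longest linear sequence: 19 steps from 1.

Risk 1 (step 10). The inner methyl may raise the barrier so far that C3–C5 homolysis (cis–trans isomerisation, erosion of enantiopurity) and thermal loss or migration of boron compete at the temperature needed. An outer boryl group together with an inner methyl has not been examined. The fallback puts the C1 oxygen on the alkene before the rearrangement, so that no allylboronate has to survive heating. It sets out from 16. A Chan–Lam–Evans-type coupling with 4-methoxybenzyl alcohol (Cu(OAc)2, Et3N, air, rt) exchanges boron for oxygen with retention of the E geometry and gives the E enol ether F1. Heating this compound in toluene or xylene runs the same boat rearrangement, which is known for E 1-oxygenated alkene termini. It delivers 20, where the route is rejoined and steps 11 and 12 fall away.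

Risk 2 (step 6). The C3 proton lies on the hindered face and may be removed slowly, the enolate may open the ring on warming, or alkylation may take place on the wrong face. The fallback brings the methyl group in with the carbene and sets out from 8. Methyl 2-diazopropanoate F2 is made from methyl 2-methylacetoacetate by deacylative diazo transfer (4-acetamidobenzenesulfonyl azide, DBU, MeCN). It is decomposed with Rh2(S-PTTL)4 in hexane/CH2Cl2 at −78 °C, conditions known to favour cyclopropanation over β-hydride shift for α-alkyl diazoesters. The isomer with the ester cis to the cyclopentenyl group, the methyl ester F3, is separated, accepting that it may be the minor one. LiAlH4 then reduces it to 13, where the route is rejoined.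

Risk 3 (step 14). The electron-transfer reduction may show poor facial selectivity at C5, or C6 may epimerise during it. The fallback sets C5 last, by hydride delivery from the C10 hydroxyl, and sets out from 21. NaBH4 (MeOH, 0 °C) should give mainly the C5-epimeric alcohol F4. Ketal hydrolysis as in step 15 gives the epimeric hydroxy ketone F5, and isopropylcerium addition as in step 16 gives the epimeric diol F6. Dess–Martin periodinane oxidises only the secondary alcohol, to the β-hydroxy ketone F7. Evans–Saksena reduction (Me4N[BH(OAc)3], MeCN/AcOH, −20 °C) binds boron to the α C10–OH and delivers hydride to the α face of C5. This gives 24, where the route is rejoined.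

Further compounds
F1 | step 10 | analogue of 16 with (E)-2-(4-methoxybenzyloxy)ethenyl on C3 (3R,5S) | C[C@]1(/C=C/OCc2ccc(OC)cc2)C[C@@]1(O[Si](C)(C)C(C)(C)C)C3=C(C)CCC34OCCO4
F2 | step 6 | methyl 2-diazopropanoate | CC(=[N+]=[N-])C(=O)OC
F3 | step 6 | methyl (1S,2R)-2-(tert-butyldimethylsilyloxy)-1-methyl-2-(7-methyl-1,4-dioxaspiro[4.4]non-6-en-6-yl)cyclopropane-1-carboxylate | C[C@]1(C(=O)OC)C[C@@]1(O[Si](C)(C)C(C)(C)C)C2=C(C)CCC23OCCO3
F4 | step 14 | C5 epimer of 22 (α-OH) | COc1ccc(CO[C@@H]2C=C(C)C[C@@H](O)[C@@H]3[C@]2(C)CCC34OCCO4)cc1
F5 | step 14 | C5 epimer of 23 | COc1ccc(CO[C@@H]2C=C(C)C[C@@H](O)[C@@H]3[C@]2(C)CCC3=O)cc1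
F6 | step 14 | C5 epimer of 24 | COc1ccc(CO[C@@H]2C=C(C)C[C@@H](O)[C@@H]3[C@]2(C)CC[C@@]3(O)C(C)C)cc1
F7 | step 14 | C5 ketone with C10 tertiary alcohol | COc1ccc(CO[C@@H]2C=C(C)CC(=O)[C@@H]3[C@]2(C)CC[C@@]3(O)C(C)C)cc1
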